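**Retrosynthetic overview**

- The central single bond of the diene is made last, by Stille coupling of an alkenyl iodide on the finished peroxylactone with an alkenylstannane.
- The 1,2-dioxane is cut twice, at C4–C4a (ring CH2 to the quaternary carbon that carries the lactone oxygen) and at O2–C3. This is a stepwise (4+2) annulation of a 1,1-disubstituted alkene with a four-atom C–C–O–O unit.
- Enabling feature: C4a (methyl, lactone oxygen) is a masked ketone carbon that can be reached as a cyclic acyloxocarbenium ion. It stands 1,3 through the ring CH2 to C3, a tertiary-cation position, and the peroxide oxygen on the neighbouring ring-fusion carbon C7a is placed to capture that cation in a six-membered ring.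
- Ring order: γ-lactone first (closed in the flask from a γ-keto tert-butyl ester), then the 1,2-dioxane; the phenyl ring is bought. The peroxide carbon comes from proline aminoxylation followed by SN2 with H2O2; the side-chain methyl carbon comes from (R)-3-bromo-2-methylpropan-1-ol.

Key step: step 10

Remark: tert-butyl 4-oxopentanoate, (R)-3-bromo-2-methylpropan-1-ol and but-2-yn-1-ylbenzene are taken as purchasable, and all peroxides are assumed to be handled cold, shielded and free of metal traces.

**Route**

Step 1
Reactants: 1 tert-butyl 4-oxopentanoate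
Product: 2 tert-butyl (3R)-4-oxo-3-[(phenylamino)oxy]pentanoate
Conditions: PhNO (1 equiv, slow addition), L-proline (20 mol %), 1 (3 equiv), DMSO, rt
Reagents that add atoms: nitrosobenzene, O=Nc1ccccc1
Why: Proline-catalysed α-aminoxylation (O-selective nitroso aldol reaction of the enamine), in which the more substituted enamine forms toward C3 and hydrogen bonding from the carboxylic acid steers nitrosobenzene to one enamine face, so the (3R) centre is set under catalyst control.

Step 2
Reactants: 2 tert-butyl (3R)-4-oxo-3-[(phenylamino)oxy]pentanoate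
Product: 3 tert-butyl (3R)-3-hydroxy-4-oxopentanoate
Conditions: H2 (1 atm), Pd/C (5 mol %), EtOAc, rt
Reagents that add atoms: none
Why: Hydrogenolysis of the weak N–O bond leaves the C–O bond and the stereocentre untouched.

Step 3
Reactants: 3 tert-butyl (3R)-3-hydroxy-4-oxopentanoate
Product: 4 tert-butyl (3R)-4-oxo-3-{[(trifluoromethyl)sulfonyl]oxy}pentanoate
Conditions: Tf2O (1.1 equiv), 2,6-lutidine (1.2 equiv), CH2Cl2, −78 °C; used crude
Reagents that add atoms: trifluoromethanesulfonic anhydride, O=S(=O)(OS(=O)(=O)C(F)(F)F)C(F)(F)F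
Why: O-Sulfonylation of the secondary alcohol at low temperature with a hindered base keeps the C–O bond, so the configuration stays (3R).

Step 4
Reactants: 4 tert-butyl (3R)-4-oxo-3-{[(trifluoromethyl)sulfonyl]oxy}pentanoate
Product: 5 tert-butyl (3S)-3-hydroperoxy-4-oxopentanoate
Conditions: anhydrous H2O2 in Et2O (5 equiv), NaHCO3 (2 equiv), CH2Cl2, −40 → 0 °C
Reagents that add atoms: hydrogen peroxide, OO
Why: SN2 perhydrolysis of a sulfonate, here a very reactive α-keto triflate, should proceed with inversion to the (3S) hydroperoxide, and the weakly basic medium avoids Kornblum–DeLaMare fragmentation and elimination.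

Step 5
Reactants: 5 tert-butyl (3S)-3-hydroperoxy-4-oxopentanoate
Product: 6 tert-butyl (3S)-4-oxo-3-[(triethylsilyl)peroxy]pentanoate
Conditions: Et3SiOTf (1.05 equiv), 2,6-lutidine (1.2 equiv), CH2Cl2, −78 °C
Reagents that add atoms: triethylsilyl trifluoromethanesulfonate, CC[Si](CC)(CC)OS(=O)(=O)C(F)(F)F
Why: O-Silylation of the hydroperoxide, the most acidic and accessible site, at −78 °C does not involve the stereocentre.

Step 6
Reactants: 7 (2R)-3-bromo-2-methylpropan-1-ol
Product: 9 (2S)-2,4-dimethylpent-4-en-1-ol, via bromomagnesium alkoxide 8 (not isolated)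
Conditions: CH2=C(CH3)MgBr (2.3 equiv), Li2CuCl4 (3 mol %), THF, −20 → 0 °C; aq. NH4Cl
Reagents that add atoms: isopropenylmagnesium bromide, CC(=C)[Mg]Br
Why: Copper-catalysed cross-coupling of a primary alkyl bromide with an alkenyl Grignard reagent (the first equivalent forms alkoxide 8) leaves the stereocentre untouched, and only the CIP descriptor changes from R to S.

Step 7
Reactants: 9 (2S)-2,4-dimethylpent-4-en-1-ol
Product: 10 (4S)-5-iodo-2,4-dimethylpent-1-ene
Conditions: PPh3 (1.2 equiv), I2 (1.2 equiv), imidazole (1.5 equiv), CH2Cl2, 0 °C → rt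
Reagents that add atoms: iodine, II
Why: Appel-type iodination of the primary alcohol does not touch the stereocentre.

Step 8
Reactants: 10 (4S)-5-iodo-2,4-dimethylpent-1-ene
Product: 11 (4S)-4,6-dimethylhept-6-en-1-yne
Conditions: LiC≡CH·H2NCH2CH2NH2 (1.5 equiv), DMSO, rt
Reagents that add atoms: lithium acetylide ethylenediamine complex, [Li]C#C.NCCN
Why: SN2 alkylation of lithium acetylide by the primary iodide in a dipolar aprotic solvent.

Step 9
Reactants: 11 (4S)-4,6-dimethylhept-6-en-1-yne
Product: 13 (1E,4S)-1-iodo-2,4,6-trimethylhepta-1,6-diene, via alkenylalane 12 (not isolated)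
Conditions: AlMe3 (2 equiv), Cp2ZrCl2 (0.25 equiv), CH2Cl2, 0 °C → rt; then I2, THF, −30 °C
Reagents that add atoms: trimethylaluminium, C[Al](C)C; iodine, II
Why: Zirconium-catalysed carboalumination (Negishi) is a regioselective syn addition of Me–Al to the terminal alkyne, iodinolysis with retention gives the (E)-iodide, and the 1,1-disubstituted alkene is inert under these conditions.

Step 10
Reactants: 6 tert-butyl (3S)-4-oxo-3-[(triethylsilyl)peroxy]pentanoate; 13 (1E,4S)-1-iodo-2,4,6-trimethylhepta-1,6-diene
Product: 16 (3R,4aS,7aS)-3-[(2R,4E)-5-iodo-2,4-dimethylpent-4-en-1-yl]-3,4a-dimethyltetrahydrofuro[3,2-c][1,2]dioxin-6(3H)-one, via silyl pseudo-ester 14 (not isolated), via acyloxocarbenium triflate 15 (not isolated)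
Conditions: (a) 6, Et3SiOTf (1.1 equiv), 2,6-di-tert-butyl-4-methylpyridine (1.2 equiv), CH2Cl2, −40 → 0 °C, argon sweep; (b) 13 (1.5 equiv), Et3SiOTf (0.3 equiv), −78 → −40 °C; pyridine quench; chromatography to remove the epimer at C3
Reagents that add atoms: none
Why: Proposed new method: Et3SiOTf first closes the γ-lactone (the ester carbonyl oxygen adds 5-exo-trig to the silyl-activated ketone and the tert-butyl group leaves as 2-methylpropene) to give 14, whose ionisation gives the cyclic acyloxocarbenium ion 15; the CH2 terminus of the 1,1-disubstituted alkene of 13 then adds to the cationic carbon (Prins-type, Markovnikov), forming the C4–C4a bond, and the tertiary carbocation so produced is captured through a six-membered chair transition state by the silylated peroxide oxygen, which releases Et3Si+ and completes the 1,2-dioxane as a stepwise (4+2) annulation. The closest known reactions are the Lewis-acid (3+2) annulation of silylperoxy-substituted carbenium ions with alkenes to 1,2-dioxolanes and the Friedel–Crafts-type alkylation of arenes by α-angelica lactone or the cyclic pseudo-chloride of levulinic acid, which run through the same kind of acyloxocarbenium ion; placing the peroxide on the carbon next to the cationic centre, which turns the five-ring closure into the six-ring closure needed here, has not been shown. C4a is set relative to the existing (S) peroxide carbon by the face on which the alkene attacks 15: an electronegative substituent next to the cationic carbon of a five-membered oxocarbenium ion directs the nucleophile to the cis face (inside attack on the envelope with the C–O bond pseudo-equatorial), which gives the cis ring fusion of the target. C3 arises from a planar tertiary cation that carries CH3 and CH2R, and the two chair closures differ only in which of these groups is axial, so no useful substrate control is expected and the (3R) isomer 16 has to be separated from its C3 epimer. Beyond this the step needs chemoselectivity for the 1,1-disubstituted alkene over the iodoalkene (electron-poor and hindered), configurational stability of the carbon next to the cation (low temperature, hindered non-nucleophilic base) and an intact O–O bond (sub-stoichiometric silyl triflate below −40 °C).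

Step 11
Reactants: 17 but-2-yn-1-ylbenzene
Product: 19 [(2E)-3-iodobut-2-en-1-yl]benzene, via alkenylzirconocene chloride 18 (not isolated)
Conditions: Cp2Zr(H)Cl (1.3 equiv), THF, rt → 40 °C; then I2, 0 °C
Reagents that add atoms: iodine, II
Why: Hydrozirconation is a syn addition, equilibration with a slight excess of Cp2Zr(H)Cl should place zirconium on the less hindered methyl-bearing carbon, and iodinolysis with retention gives the (E)-iodide.

Step 12
Reactants: 19 [(2E)-3-iodobut-2-en-1-yl]benzene
Product: 21 tributyl[(2E)-1-phenylbut-2-en-2-yl]stannane, via alkenyllithium 20 (not isolated)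
Conditions: t-BuLi (2.1 equiv), Et2O, −78 °C; then Bu3SnCl, −78 °C → rt
Reagents that add atoms: tributyltin chloride, CCCC[Sn](Cl)(CCCC)CCCC
Why: Iodine–lithium exchange and stannylation both proceed with retention of the alkene geometry.

Step 13
Reactants: 16 (3R,4aS,7aS)-3-[(2R,4E)-5-iodo-2,4-dimethylpent-4-en-1-yl]-3,4a-dimethyltetrahydrofuro[3,2-c][1,2]dioxin-6(3H)-one; 21 tributyl[(2E)-1-phenylbut-2-en-2-yl]stannane
Product: 22 (3R,4aS,7aS)-3,4a-dimethyl-3-[(2R,4E,6E)-2,4,6-trimethyl-8-phenylocta-4,6-dien-1-yl]tetrahydrofuro[3,2-c][1,2]dioxin-6(3H)-one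
Conditions: Pd2(dba)3 (5 mol %), AsPh3 (20 mol %), NMP, 40 °C, dark
Reagents that add atoms: none
Why: Stille coupling joins the two alkenyl partners with retention of both geometries under neutral conditions, and dialkyl peroxides are known to survive palladium-catalysed cross-coupling when strongly reducing phosphines are avoided (hence AsPh3).

**Compound list**

1 | tert-butyl 4-oxopentanoate | CC(=O)CCC(=O)OC(C)(C)C | starting material
2 | tert-butyl (3R)-4-oxo-3-[(phenylamino)oxy]pentanoate | CC(=O)[C@H](ONc1ccccc1)CC(=O)OC(C)(C)C | intermediate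
3 | tert-butyl (3R)-3-hydroxy-4-oxopentanoate | CC(=O)[C@H](O)CC(=O)OC(C)(C)C | intermediate
4 | tert-butyl (3R)-4-oxo-3-{[(trifluoromethyl)sulfonyl]oxy}pentanoate | CC(=O)[C@H](OS(=O)(=O)C(F)(F)F)CC(=O)OC(C)(C)C | intermediate
5 | tert-butyl (3S)-3-hydroperoxy-4-oxopentanoate | CC(=O)[C@@H](OO)CC(=O)OC(C)(C)C | intermediate
6 | tert-butyl (3S)-4-oxo-3-[(triethylsilyl)peroxy]pentanoate | CC(=O)[C@@H](OO[Si](CC)(CC)CC)CC(=O)OC(C)(C)C | intermediate
7 | (2R)-3-bromo-2-methylpropan-1-ol | OC[C@@H](C)CBr | starting material
8 | bromomagnesium (2R)-3-bromo-2-methylpropan-1-olate | Br[Mg]OC[C@@H](C)CBr | intermediate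
9 | (2S)-2,4-dimethylpent-4-en-1-ol | OC[C@@H](C)CC(C)=C | intermediate
10 | (4S)-5-iodo-2,4-dimethylpent-1-ene | IC[C@@H](C)CC(C)=C | intermediate
11 | (4S)-4,6-dimethylhept-6-en-1-yne | C#CC[C@@H](C)CC(C)=C | intermediate
12 | dimethyl[(1E,4S)-2,4,6-trimethylhepta-1,6-dien-1-yl]alumane | C[Al](C)/C=C(\C)C[C@@H](C)CC(C)=C | intermediate
13 | (1E,4S)-1-iodo-2,4,6-trimethylhepta-1,6-diene | I/C=C(\C)C[C@@H](C)CC(C)=C | intermediate
14 | (4S,5RS)-5-methyl-5-[(triethylsilyl)oxy]-4-[(triethylsilyl)peroxy]oxolan-2-one | CC1(O[Si](CC)(CC)CC)OC(=O)C[C@@H]1OO[Si](CC)(CC)CC | intermediate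
15 | (4S)-5-methyl-2-oxo-4-[(triethylsilyl)peroxy]oxolan-5-ylium trifluoromethanesulfonate (cyclic acyloxocarbenium ion) | CC1=[O+]C(=O)C[C@@H]1OO[Si](CC)(CC)CC.[O-]S(=O)(=O)C(F)(F)F | intermediate
16 | (3R,4aS,7aS)-3-[(2R,4E)-5-iodo-2,4-dimethylpent-4-en-1-yl]-3,4a-dimethyltetrahydrofuro[3,2-c][1,2]dioxin-6(3H)-one | I/C=C(\C)C[C@@H](C)C[C@]1(C)C[C@]2(C)OC(=O)C[C@@H]2OO1 | intermediate
17 | but-2-yn-1-ylbenzene | CC#CCc1ccccc1 | starting material
18 | chloridobis(cyclopentadienyl)[(2E)-1-phenylbut-2-en-2-yl]zirconium | C/C(=C\Cc1ccccc1)[Zr](Cl)(C1C=CC=C1)C1C=CC=C1 | intermediate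
19 | [(2E)-3-iodobut-2-en-1-yl]benzene | C/C(I)=C\Cc1ccccc1 | intermediate
20 | [(2Z)-1-phenylbut-2-en-2-yl]lithium | C/C([Li])=C\Cc1ccccc1 | intermediate
21 | tributyl[(2E)-1-phenylbut-2-en-2-yl]stannane | C/C(=C\Cc1ccccc1)[Sn](CCCC)(CCCC)CCCC | intermediate
22 | (3R,4aS,7aS)-3,4a-dimethyl-3-[(2R,4E,6E)-2,4,6-trimethyl-8-phenylocta-4,6-dien-1-yl]tetrahydrofuro[3,2-c][1,2]dioxin-6(3H)-one | CC(=C\Cc1ccccc1)/C=C(\C)C[C@@H](C)C[C@]1(C)C[C@]2(C)OC(=O)C[C@@H]2OO1 | target

**Step count and risks**

Total step count: 13. Longest linear sequence: 7 steps (steps 1–5, 10 and 13, from 1 to 22).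

Step 10 (Proposed new method). What may go wrong:
- The tertiary carbocation may lose a proton (ene-type termination) or the silyl triflate may heterolyse the O–O bond before the ring closes.
- Capture of the planar cation is expected to be unselective at C3.
- The alkene may attack the oxocarbenium ion trans to the peroxide, which would lead to the trans-fused isomer.

Fallback (known reactions only), from 13 back to 16. A copper bis(oxazoline)-catalysed carbonyl-ene reaction of 13 with methyl pyruvate ([Cu(t-Bu-box)](SbF6)2, ligand antipode chosen to give the (2S) alcohol, CH2Cl2; hydrogen taken from the allylic methyl group) forms the same CH2–C(quaternary) bond without a ring and should give methyl (2S,6S,8E)-2-hydroxy-9-iodo-2,6,8-trimethyl-4-methylidenenon-8-enoate F1. Reduction with i-Bu2AlH at −78 °C gives (2S,6S,8E)-2-hydroxy-9-iodo-2,6,8-trimethyl-4-methylidenenon-8-enal F2, which with Ph3P=C=C=O closes the butenolide (5S)-5-[(4S,6E)-7-iodo-4,6-dimethyl-2-methylidenehept-6-en-1-yl]-5-methylfuran-2(5H)-one F3. Mukaiyama–Isayama hydroperoxysilylation of the 1,1-disubstituted alkene (Co(thd)2, thd = 2,2,6,6-tetramethylheptane-3,5-dionate, O2, Et3SiH) gives (5S)-5-[(2RS,4R,6E)-7-iodo-2,4,6-trimethyl-2-[(triethylsilyl)peroxy]hept-6-en-1-yl]-5-methylfuran-2(5H)-one F4. Desilylation (HF·pyridine) and Et2NH in CF3CH2OH then close the 1,2-dioxane by intramolecular oxa-Michael addition and return to the route at 16, again after separation of the C3 epimer.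

Step 4. What may go wrong: β-elimination toward the conjugated enedione, loss of configuration by enolisation of the α-keto triflate or by participation of the ketone as its perhydrate, and base-induced fragmentation of the α-hydroperoxy ketone.

Fallback, from 1 directly to 5. Amino-acid-catalysed α-oxidation of the ketone with singlet oxygen (O2, tetraphenylporphyrin, visible light, catalyst antipode chosen to give the (3S) hydroperoxide, DMSO) is an electrophilic oxygenation of the enamine that avoids the triflate altogether. Lower enantiomeric purity is to be expected; no new compound is made.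

Step 13. What may go wrong: slow transmetalation of the hindered alkenylstannane leaves zerovalent palladium time to insert into the O–O bond, and protodestannylation competes.

Fallback with reversed polarity, from 13 back to 22. Miyaura borylation of 13 (B2pin2, PdCl2(dppf), KOPh, toluene, 50 °C) gives 4,4,5,5-tetramethyl-2-[(1E,4S)-2,4,6-trimethylhepta-1,6-dien-1-yl]-1,3,2-dioxaborolane F5. Annulation with 6 under the conditions of step 10 gives (3R,4aS,7aS)-3-[(2R,4E)-2,4-dimethyl-5-(4,4,5,5-tetramethyl-1,3,2-dioxaborolan-2-yl)pent-4-en-1-yl]-3,4a-dimethyltetrahydrofuro[3,2-c][1,2]dioxin-6(3H)-one F6. Suzuki–Miyaura coupling with iodide 19 (PdCl2(dppf), K3PO4, THF/H2O, rt) returns to the route at 22; step 12 is then not needed.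

Further compounds
F1 | step 10 | methyl (2S,6S,8E)-2-hydroxy-9-iodo-2,6,8-trimethyl-4-methylidenenon-8-enoate | I/C=C(\C)C[C@@H](C)CC(=C)C[C@](C)(O)C(=O)OC
F2 | step 10 | (2S,6S,8E)-2-hydroxy-9-iodo-2,6,8-trimethyl-4-methylidenenon-8-enal | I/C=C(\C)C[C@@H](C)CC(=C)C[C@](C)(O)C=O
F3 | step 10 | (5S)-5-[(4S,6E)-7-iodo-4,6-dimethyl-2-methylidenehept-6-en-1-yl]-5-methylfuran-2(5H)-one | I/C=C(\C)C[C@@H](C)CC(=C)C[C@]1(C)OC(=O)C=C1
F4 | step 10 | (5S)-5-[(2RS,4R,6E)-7-iodo-2,4,6-trimethyl-2-[(triethylsilyl)peroxy]hept-6-en-1-yl]-5-methylfuran-2(5H)-one | I/C=C(\C)C[C@@H](C)CC(C)(OO[Si](CC)(CC)CC)C[C@]1(C)OC(=O)C=C1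
F0 | step 4 | none | none
F5 | step 13 | 4,4,5,5-tetramethyl-2-[(1E,4S)-2,4,6-trimethylhepta-1,6-dien-1-yl]-1,3,2-dioxaborolane | CC1(C)OB(/C=C(\C)C[C@@H](C)CC(C)=C)OC1(C)C
F6 | step 13 | (3R,4aS,7aS)-3-[(2R,4E)-2,4-dimethyl-5-(4,4,5,5-tetramethyl-1,3,2-dioxaborolan-2-yl)pent-4-en-1-yl]-3,4a-dimethyltetrahydrofuro[3,2-c][1,2]dioxin-6(3H)-one | CC1(C)OB(/C=C(\C)C[C@@H](C)C[C@]2(C)C[C@]3(C)OC(=O)C[C@@H]3OO2)OC1(C)C
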